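**Strategy.** Everything rests on reading the five-membered ring C8–C12 (C9=O, C10–Cl, C11=, C12–OH/octenyl, C8–side chain) as a Piancatelli retron. This ring is a 4-hydroxy-4,5-dialkyl-2-chlorocyclopent-2-enone. C9–C12 are the four carbons of a 3-chloro-5-[(Z)-oct-2-enyl]furan and C8 is its carbinol carbon. In one operation aqueous Lewis acid ionises the C8 acetate, water adds at C12, the furan opens, and a conrotatory 4π closure forms C8–C12. This creates the ring, the C12 tertiary alcohol and both ring stereocentres, and delivers the target itself. The precursor is the furfuryl tetraacetate (both C8 epimers converge). It is assembled from a D-xylose-derived C1–C8 aldehyde ester (xylose C1–C5 = C4–C8) and the C2-lithiated chlorofuran.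

Key step: step 15

Assumption: prostanoid numbering is used throughout (C1 ester carbon, C5–C7 acetoxy carbons, ring C8–C12, octenyl C13–C20). The C8 configuration of all furfuryl compounds is left uncontrolled because ionisation in the key step erases it.

**Route**

Step 1
Reactants: 1 D-xylose
Product: 2 D-xylose diethyl dithioacetal
Conditions: EtSH, conc. HCl, 0 °C
Reagents that add atoms: ethanethiol, CCS
Why: Fischer dithioacetalisation opens the hemiacetal to the acyclic chain and masks C1 (future C4) without touching the three carbinol centres that become C5, C6 and C7.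

Step 2
Reactants: 2 D-xylose diethyl dithioacetal
Product: 3 2,3,4,5-tetra-O-triethylsilyl-D-xylose diethyl dithioacetal
Conditions: TESCl, imidazole, DMF, 0 °C → rt
Reagents that add atoms: chlorotriethylsilane, CC[Si](Cl)(CC)CC
Why: Exhaustive silylation gives four fluoride-labile ethers whose primary member can later be addressed alone, and it avoids benzyl ethers, whose hydrogenolysis would not spare the furan, the C–Cl bond or the Z-alkene.

Step 3
Reactants: 3 2,3,4,5-tetra-O-triethylsilyl-D-xylose diethyl dithioacetal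
Product: 4 (2R,3S,4R)-2,3,4,5-tetrakis(triethylsilyloxy)pentanal (tetra-O-TES-aldehydo-D-xylose)
Conditions: I2, NaHCO3, acetone/H2O, 0 °C
Reagents that add atoms: water, O
Why: Iodine-mediated oxidative hydrolysis of a dithioacetal under bicarbonate buffer is fast at 0 °C and should leave the TES ethers and the α-silyloxy stereocentre intact.

Step 4
Reactants: 4 (2R,3S,4R)-2,3,4,5-tetrakis(triethylsilyloxy)pentanal; 5 (2-carboxyethyl)triphenylphosphonium bromide
Product: 8 methyl (3Z,5S,6R,7R)-5,6,7,8-tetrakis(triethylsilyloxy)oct-3-enoate, via sodium 3-(triphenyl-λ5-phosphanylidene)propanoate 6 (not isolated), via sodium (3Z,5S,6R,7R)-5,6,7,8-tetrakis(triethylsilyloxy)oct-3-enoate 7 (not isolated)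
Conditions: 5, NaHMDS (2 equiv per 5), THF, −78 → 0 °C; 4, −78 °C → rt; then MeI, DMF, rt
Reagents that add atoms: iodomethane, CI
Why: Wittig olefination with the non-stabilised carboxylate ylide (the carboxylate charge restrains expulsion of Ph3P) adds C1–C3, and SN2 O-methylation of the sodium carboxylate in the same flask spares the TES ethers an acidic work-up; no stereocentre is formed, the alkene geometry is removed in step 5, and low temperature should preserve C5.

Step 5
Reactants: 8 methyl (3Z,5S,6R,7R)-5,6,7,8-tetrakis(triethylsilyloxy)oct-3-enoate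
Product: 9 methyl (5S,6R,7R)-5,6,7,8-tetrakis(triethylsilyloxy)octanoate
Conditions: H2 (1 atm), Pd/C, EtOAc, rt
Reagents that add atoms: none
Why: Catalytic hydrogenation of the disubstituted alkene in a non-protic solvent should leave TES ethers and ester untouched, and it is done before any furan, C–Cl bond or Z-octenyl group is present.

Step 6
Reactants: 9 methyl (5S,6R,7R)-5,6,7,8-tetrakis(triethylsilyloxy)octanoate
Product: 10 methyl (5S,6R,7S)-8-oxo-5,6,7-tris(triethylsilyloxy)octanoate
Conditions: (COCl)2, DMSO, CH2Cl2, −78 → −40 °C; Et3N, −78 → 0 °C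
Reagents that add atoms: none
Why: In a Swern oxidation applied directly to a silyl ether, chlorodimethylsulfonium chloride cleaves only the unhindered primary O–TES bond and the alkoxysulfonium salt collapses with Et3N to the aldehyde, while the secondary TES ethers, the ester and C7 should stay intact at low temperature.

Step 7
Reactants: 11 (Z)-oct-2-en-1-ol
Product: 12 (Z)-1-bromooct-2-ene
Conditions: CBr4, PPh3, CH2Cl2, 0 °C
Reagents that add atoms: tetrabromomethane, BrC(Br)(Br)Br
Why: The Appel reaction displaces the primary allylic oxyphosphonium ion by SN2 under neutral conditions, so the Z geometry should be kept.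

Step 8
Reactants: 13 3-bromofuran
Product: 15 3-bromo-2-(trimethylsilyl)furan, via 3-bromo-2-lithiofuran 14 (not isolated)
Conditions: LDA, THF, −78 °C; TMSCl, −78 °C → rt
Reagents that add atoms: chlorotrimethylsilane, C[Si](C)(C)Cl
Why: Halogen-directed deprotonation of a 3-halofuran occurs at C2 (flanked by O and Br), and silylation blocks this most acidic position so that C5 can be functionalised next.

Step 9
Reactants: 15 3-bromo-2-(trimethylsilyl)furan
Product: 17 3-chloro-2-(trimethylsilyl)furan, via 3-lithio-2-(trimethylsilyl)furan 16 (not isolated)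
Conditions: n-BuLi, Et2O, −78 °C; C2Cl6, −78 °C → rt
Reagents that add atoms: hexachloroethane, ClC(Cl)(Cl)C(Cl)(Cl)Cl
Why: Bromine–lithium exchange at −78 °C (C2 is blocked, so the 3-lithiofuran cannot drift there) followed by electrophilic chlorination with hexachloroethane replaces Br by Cl on a non-volatile silane.

Step 10
Reactants: 17 3-chloro-2-(trimethylsilyl)furan; 12 (Z)-1-bromooct-2-ene
Product: 19 [3-chloro-5-[(Z)-oct-2-en-1-yl]furan-2-yl]trimethylsilane, via 3-chloro-5-lithio-2-(trimethylsilyl)furan 18 (not isolated)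
Conditions: n-BuLi, THF, −78 → −20 °C; 12, −78 °C → rt
Reagents that add atoms: none
Why: The C–Cl bond does not exchange with n-BuLi, so the only remaining α-position (C5) is deprotonated, and SN2 alkylation of the furyllithium with the primary allylic bromide should install C13–C20 with the Z-alkene retained.

Step 11
Reactants: 19 [3-chloro-5-[(Z)-oct-2-en-1-yl]furan-2-yl]trimethylsilane
Product: 20 4-chloro-2-[(Z)-oct-2-en-1-yl]furan (= 3-chloro-5-octenylfuran)
Conditions: TBAF·3H2O, THF, 0 °C → rt
Reagents that add atoms: none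
Why: Fluoride-induced protodesilylation of a 2-silylfuran is eased by the adjacent chlorine, which stabilises the departing furyl anion, and the conditions are mild enough for the skipped furan/alkene unit.

Step 12
Reactants: 20 4-chloro-2-[(Z)-oct-2-en-1-yl]furan; 10 methyl (5S,6R,7S)-8-oxo-5,6,7-tris(triethylsilyloxy)octanoate
Product: 23 methyl (5S,6R,7R,8RS)-8-[3-chloro-5-[(Z)-oct-2-en-1-yl]furan-2-yl]-8-hydroxy-5,6,7-tris(triethylsilyloxy)octanoate, via 3-chloro-2-lithio-5-[(Z)-oct-2-en-1-yl]furan 21 (not isolated), via the lithium C8-alkoxide of the adduct 22 (not isolated)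
Conditions: LDA, THF, −78 °C; 10, −78 °C; AcOH/THF quench at −78 °C
Reagents that add atoms: none
Why: Kinetic chlorine- and oxygen-flanked α-deprotonation by LDA at −78 °C should outrun removal of the C13 hydrogens, and 1,2-addition of the heteroaryllithium to the aldehyde is much faster than attack on the remote methyl ester; the new C8 centre forms as a mixture that needs no control, and any O7→O8 silyl shift is harmless.

Step 13
Reactants: 23 methyl (5S,6R,7R,8RS)-8-[3-chloro-5-[(Z)-oct-2-en-1-yl]furan-2-yl]-8-hydroxy-5,6,7-tris(triethylsilyloxy)octanoate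
Product: 24 methyl (5S,6R,7S,8RS)-8-[3-chloro-5-[(Z)-oct-2-en-1-yl]furan-2-yl]-5,6,7,8-tetrahydroxyoctanoate
Conditions: HF·pyridine, pyridine, THF, 0 °C; crude product used at once
Reagents that add atoms: none
Why: Buffered fluoride cleavage of secondary TES ethers is fast at 0 °C, too mild to ionise the deactivated furfuryl alcohol, and neither basic nor acidic enough to drive δ-lactonisation of the 5-hydroxy ester before acetylation.

Step 14
Reactants: 24 methyl (5S,6R,7S,8RS)-8-[3-chloro-5-[(Z)-oct-2-en-1-yl]furan-2-yl]-5,6,7,8-tetrahydroxyoctanoate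
Product: 25 methyl (5S,6R,7S,8RS)-5,6,7,8-tetraacetoxy-8-[3-chloro-5-[(Z)-oct-2-en-1-yl]furan-2-yl]octanoate
Conditions: Ac2O, pyridine, DMAP (cat.), CH2Cl2, 0 °C → rt
Reagents that add atoms: acetic anhydride, CC(=O)OC(C)=O
Why: DMAP-catalysed exhaustive O-acetylation installs the three acetates of the target and the C8 nucleofuge in one operation, touches no stereocentre and makes any acyl migration degenerate.

Step 15
Reactants: 25 methyl (5S,6R,7S,8RS)-5,6,7,8-tetraacetoxy-8-[3-chloro-5-[(Z)-oct-2-en-1-yl]furan-2-yl]octanoate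
Product: 28 punaglandin 2, methyl (5S,6R,7R)-5,6,7-triacetoxy-7-[(1R,2S)-4-chloro-2-hydroxy-2-[(Z)-oct-2-en-1-yl]-5-oxocyclopent-3-en-1-yl]heptanoate (5S,6R,7R,8R,12S), via the 1,4-dihydroxy-3-chloropentadienyl cation 26 (not isolated), via 8-epi-punaglandin 2 27 (not isolated)
Conditions: Dy(OTf)3 (20 mol %), t-BuOH/H2O 5:1, 80 °C, Ar; chromatography
Reagents that add atoms: water, O
Why: The Lewis acid ionises the furfuryl C8 acetate (both C8 epimers, with or without assistance by the C7 acetate, give the same furan-stabilised cation), water adds at the alkylated furan carbon C12, and the hemiketal opens to cation 26, whose enol lies regiospecifically at C8=C9. This is the Piancatelli rearrangement, established under aqueous Lewis-acid catalysis for 5-alkyl-2-furylcarbinols, which give 4-hydroxy-4-alkyl-5-substituted cyclopent-2-enones; the chlorine sits on the central carbon C10 of the cation and blocks neither terminus, and it and the acetoxy groups should only slow the ionisation. The cyclopentenone ring closes by thermally allowed conrotatory 4π electrocyclisation between the termini C8 and C12, and proton loss leaves the former furan oxygen as C9=O with C10–Cl in the enone. C12 is fixed by the sense of conrotation, which the C7 stereocentre must bias: A(1,3) strain with the C9 hydroxyl holds C7–H in the dienol plane, C12 should bond to the C8 face anti to the bulkier, better σ-donating C6 chain (the face of the small acetoxy group), and from the usual out,out cation (side chain and C12–OH outside) this gives 12S with OH trans to the side chain, i.e. 27. C8 is then fixed thermodynamically, since acid-catalysed keto–enol exchange in the same flask should move the branched side chain trans to the octenyl group and cis to the hydroxyl (8R), and the neutral enol, unlike an enolate, should reketonise faster than it expels the C7 acetate. The step needs C8–O ionisation to win over ester hydrolysis and over capture of the cation by side-chain oxygen, which the all-acetate design secures (O7/O8 acyl shifts are degenerate, O5 cannot close a tetrahydrofuran onto C8), and minor C12 isomers are removable because C5–C7 make them diastereomers.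

**Compound list**

1 | D-xylose (drawn open-chain) | O=C[C@H](O)[C@@H](O)[C@H](O)CO | starting material
2 | D-xylose diethyl dithioacetal | CCSC(SCC)[C@H](O)[C@@H](O)[C@H](O)CO | intermediate
3 | 2,3,4,5-tetra-O-triethylsilyl-D-xylose diethyl dithioacetal | CCSC(SCC)[C@H](O[Si](CC)(CC)CC)[C@@H](O[Si](CC)(CC)CC)[C@H](O[Si](CC)(CC)CC)CO[Si](CC)(CC)CC | intermediate
4 | (2R,3S,4R)-2,3,4,5-tetrakis(triethylsilyloxy)pentanal | O=C[C@H](O[Si](CC)(CC)CC)[C@@H](O[Si](CC)(CC)CC)[C@H](O[Si](CC)(CC)CC)CO[Si](CC)(CC)CC | intermediate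
5 | (2-carboxyethyl)triphenylphosphonium bromide | [Br-].OC(=O)CC[P+](c1ccccc1)(c1ccccc1)c1ccccc1 | starting material
6 | sodium 3-(triphenyl-λ5-phosphanylidene)propanoate (ylide) | [Na+].[O-]C(=O)CC=P(c1ccccc1)(c1ccccc1)c1ccccc1 | intermediate
7 | sodium (3Z,5S,6R,7R)-5,6,7,8-tetrakis(triethylsilyloxy)oct-3-enoate | [Na+].[O-]C(=O)C/C=C\[C@H](O[Si](CC)(CC)CC)[C@@H](O[Si](CC)(CC)CC)[C@H](O[Si](CC)(CC)CC)CO[Si](CC)(CC)CC | intermediate
8 | methyl (3Z,5S,6R,7R)-5,6,7,8-tetrakis(triethylsilyloxy)oct-3-enoate | COC(=O)C/C=C\[C@H](O[Si](CC)(CC)CC)[C@@H](O[Si](CC)(CC)CC)[C@H](O[Si](CC)(CC)CC)CO[Si](CC)(CC)CC | intermediate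
9 | methyl (5S,6R,7R)-5,6,7,8-tetrakis(triethylsilyloxy)octanoate | COC(=O)CCC[C@H](O[Si](CC)(CC)CC)[C@@H](O[Si](CC)(CC)CC)[C@H](O[Si](CC)(CC)CC)CO[Si](CC)(CC)CC | intermediate
10 | methyl (5S,6R,7S)-8-oxo-5,6,7-tris(triethylsilyloxy)octanoate | COC(=O)CCC[C@H](O[Si](CC)(CC)CC)[C@@H](O[Si](CC)(CC)CC)[C@H](O[Si](CC)(CC)CC)C=O | intermediate
11 | (Z)-oct-2-en-1-ol | CCCCC/C=C\CO | starting material
12 | (Z)-1-bromooct-2-ene | CCCCC/C=C\CBr | intermediate
13 | 3-bromofuran | Brc1ccoc1 | starting material
14 | 3-bromo-2-lithiofuran | [Li]c1occc1Br | intermediate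
15 | 3-bromo-2-(trimethylsilyl)furan | C[Si](C)(C)c1occc1Br | intermediate
16 | 3-lithio-2-(trimethylsilyl)furan | C[Si](C)(C)c1occc1[Li] | intermediate
17 | 3-chloro-2-(trimethylsilyl)furan | C[Si](C)(C)c1occc1Cl | intermediate
18 | 3-chloro-5-lithio-2-(trimethylsilyl)furan | C[Si](C)(C)c1oc([Li])cc1Cl | intermediate
19 | [3-chloro-5-[(Z)-oct-2-en-1-yl]furan-2-yl]trimethylsilane | CCCCC/C=C\Cc1cc(Cl)c(o1)[Si](C)(C)C | intermediate
20 | 4-chloro-2-[(Z)-oct-2-en-1-yl]furan | CCCCC/C=C\Cc1cc(Cl)co1 | intermediate
21 | 3-chloro-2-lithio-5-[(Z)-oct-2-en-1-yl]furan | CCCCC/C=C\Cc1cc(Cl)c([Li])o1 | intermediate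
22 | lithium C8-alkoxide of 23 (C8 epimers) | CCCCC/C=C\Cc1cc(Cl)c(o1)C([O-])[C@@H](O[Si](CC)(CC)CC)[C@H](O[Si](CC)(CC)CC)[C@H](CCCC(=O)OC)O[Si](CC)(CC)CC.[Li+] | intermediate
23 | methyl (5S,6R,7R,8RS)-8-[3-chloro-5-[(Z)-oct-2-en-1-yl]furan-2-yl]-8-hydroxy-5,6,7-tris(triethylsilyloxy)octanoate | CCCCC/C=C\Cc1cc(Cl)c(o1)C(O)[C@@H](O[Si](CC)(CC)CC)[C@H](O[Si](CC)(CC)CC)[C@H](CCCC(=O)OC)O[Si](CC)(CC)CC | intermediate
24 | methyl (5S,6R,7S,8RS)-8-[3-chloro-5-[(Z)-oct-2-en-1-yl]furan-2-yl]-5,6,7,8-tetrahydroxyoctanoate | CCCCC/C=C\Cc1cc(Cl)c(o1)C(O)[C@@H](O)[C@H](O)[C@H](CCCC(=O)OC)O | intermediate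
25 | methyl (5S,6R,7S,8RS)-5,6,7,8-tetraacetoxy-8-[3-chloro-5-[(Z)-oct-2-en-1-yl]furan-2-yl]octanoate (key-step precursor) | CCCCC/C=C\Cc1cc(Cl)c(o1)C(OC(C)=O)[C@@H](OC(C)=O)[C@H](OC(C)=O)[C@H](CCCC(=O)OC)OC(C)=O | intermediate
26 | 1,4-dihydroxy-3-chloropentadienyl cation C8–C12 (C12-protonated ketone, C8=C9 enol, side chain outside) | CCCCC/C=C\CC(=[OH+])/C=C(Cl)\C(O)=C\[C@@H](OC(C)=O)[C@H](OC(C)=O)[C@H](CCCC(=O)OC)OC(C)=O | intermediate
27 | 8-epi-punaglandin 2 (5S,6R,7R,8S,12S) | CCCCC/C=C\C[C@@]1(O)C=C(Cl)C(=O)[C@H]1[C@@H](OC(C)=O)[C@H](OC(C)=O)[C@H](CCCC(=O)OC)OC(C)=O | intermediate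
28 | punaglandin 2 (5S,6R,7R,8R,12S) | CCCCC/C=C\C[C@@]1(O)C=C(Cl)C(=O)[C@@H]1[C@@H](OC(C)=O)[C@H](OC(C)=O)[C@H](CCCC(=O)OC)OC(C)=O | target

**Step count.** The route has 15 steps in total. The longest linear sequence is 10 steps (steps 1–6 and 12–15).

**Steps most likely to fail**

1. **Step 15.**
   - **Risk.** Ionisation of the doubly deactivated furfuryl acetate may be slow. Hydrolysis of the other acetates, proton loss from C13 of the cation, or loss of acetic acid across C7–C8 during the C8 equilibration could then compete. The facial bias of the conrotation may also be poor.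
   - **Fallback.** The fallback uses an ether-protected rearrangement, a separate equilibration and late acetylation; it sets out from 24 and returns at 28.
     - Persilylation of 24 (TBSOTf, 2,6-lutidine, CH2Cl2, 0 °C) would give the tetrakis-TBS ether F1.
     - Aqueous Lewis acid would ionise its furfuryl silyl ether and give the 5,6,7-tris-O-TBS chlorocyclopentenone F2. In this compound O7 neither participates nor leaves, so C8 can be equilibrated in a separate operation with mild base (Et3N, CH2Cl2) and the C12 diastereomers separated.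
     - HF·pyridine would then free the 5,6,7-triol F3.
     - Ac2O/pyridine at 0 °C without DMAP would acetylate the three secondary hydroxyls and spare the tertiary C12 hydroxyl, giving 28.

2. **Step 4.**
   - **Risk.** The carboxylate ylide may collapse by loss of triphenylphosphine before it meets the hindered aldehyde. The basic medium may also epimerise the α-silyloxy aldehyde or cause β-elimination from it.
   - **Fallback.** The fallback builds the chain by olefin metathesis; it sets out from 4 and returns at 9.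
     - Methylenation (Ph3P=CH2, THF, −78 °C → rt) would give the terminal alkene F4.
     - Cross-metathesis with methyl but-3-enoate (second-generation Hoveyda–Grubbs catalyst, CH2Cl2, 40 °C) would give mainly the (E)-enoate F5.
     - Hydrogenation as in step 5 would give 9.

3. **Step 12.**
   - **Risk.** Deprotonation at C13 may compete with ring metalation. The furyllithium may also attack the methyl ester or enolise the α-silyloxy aldehyde.
   - **Fallback.** The fallback is a base-free chromium-mediated coupling; it sets out from 19, skips step 11 and returns at 23.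
     - ipso-Iododesilylation (NIS, MeCN, 0 °C, dark) would give 3-chloro-2-iodo-5-[(Z)-oct-2-en-1-yl]furan F6.
     - Nozaki–Hiyama–Kishi coupling with 10 (CrCl2, cat. NiCl2, DMF, rt), which tolerates esters and enolisable aldehydes, would give 23.

**Further compounds**

F1 | step 15 | methyl (5S,6R,7S,8RS)-5,6,7,8-tetrakis(tert-butyldimethylsilyloxy)-8-[3-chloro-5-[(Z)-oct-2-en-1-yl]furan-2-yl]octanoate | CCCCC/C=C\Cc1cc(Cl)c(o1)C(O[Si](C)(C)C(C)(C)C)[C@@H](O[Si](C)(C)C(C)(C)C)[C@H](O[Si](C)(C)C(C)(C)C)[C@H](CCCC(=O)OC)O[Si](C)(C)C(C)(C)C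
F2 | step 15 | 5,6,7-tris-O-TBS analogue of punaglandin 2 (acetates replaced by TBS ethers, same configuration) | CCCCC/C=C\C[C@@]1(O)C=C(Cl)C(=O)[C@@H]1[C@@H](O[Si](C)(C)C(C)(C)C)[C@H](O[Si](C)(C)C(C)(C)C)[C@H](CCCC(=O)OC)O[Si](C)(C)C(C)(C)C
F3 | step 15 | 5,6,7-tri-O-deacetylpunaglandin 2 | CCCCC/C=C\C[C@@]1(O)C=C(Cl)C(=O)[C@@H]1[C@@H](O)[C@H](O)[C@H](CCCC(=O)OC)O
F4 | step 4 | (3S,4R,5R)-3,4,5,6-tetrakis(triethylsilyloxy)hex-1-ene | C=C[C@H](O[Si](CC)(CC)CC)[C@@H](O[Si](CC)(CC)CC)[C@H](O[Si](CC)(CC)CC)CO[Si](CC)(CC)CC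
F5 | step 4 | methyl (3E,5S,6R,7R)-5,6,7,8-tetrakis(triethylsilyloxy)oct-3-enoate | COC(=O)C/C=C/[C@H](O[Si](CC)(CC)CC)[C@@H](O[Si](CC)(CC)CC)[C@H](O[Si](CC)(CC)CC)CO[Si](CC)(CC)CC
F6 | step 12 | 3-chloro-2-iodo-5-[(Z)-oct-2-en-1-yl]furan | CCCCC/C=C\Cc1cc(Cl)c(I)o1
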